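## Retrosynthetic overview

1. The target comes from its 2',5'-di-O-benzyl ether by hydrogenolysis, so the air-sensitive hydroquinone of ring B appears only in the last step.
2. Ring C (the dihydropyran, the only ring built) is opened at O1–C2: Mitsunobu etherification of a ring-A phenol onto the primary alcohol of a 1,2-diarylpropane-1,3-diol.
3. The C3–C4 bond comes from an intermolecular Evans syn-aldol between the boron enolate of an (R)-4-benzyloxazolidinone arylacetyl imide (ring B) and an O-allyl salicylaldehyde (ring A). The syn adduct corresponds to 3,4-trans, and both stereocentres are set here.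
4. Both arenes come from 2,3,4-trimethoxyphenol (Dakin product of 2,3,4-trimethoxybenzaldehyde). Ring A: ortho-formylation and allylation. Ring B: oxidation to 2,3-dimethoxybenzoquinone, reductive benzylation, bromination, Pd-catalysed ester-enolate arylation.
5. Ring order: rings A and B are carried in as preformed benzenes; ring C is closed after the aldol, in the penultimate step.

Assumption: the SMILES is read as the (3S,4R) enantiomer (3,4-trans); protecting-group, redox and one-carbon reagents are named with SMILES but not numbered.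

## Route

Step 1
Reactants: 1 2,3,4-trimethoxybenzaldehyde
Product: 3 2,3,4-trimethoxyphenol, via aryl formate 2 (not isolated)
Conditions: mCPBA, CH2Cl2, 0 °C → rt; aq. NaHCO3 wash; then K2CO3 (cat.), MeOH, rt
Reagents that add atoms: mCPBA (3-chloroperoxybenzoic acid), OOC(=O)c1cccc(Cl)c1
Why: Baeyer–Villiger (Dakin-type) oxidation, in which the electron-rich aryl group migrates to oxygen and the labile aryl formate is then transesterified by methanol.

Step 2
Reactants: 3 2,3,4-trimethoxyphenol
Product: 5 2-hydroxy-3,4,5-trimethoxybenzaldehyde, via salicyl alcohol 4 (not isolated)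
Conditions: MgCl2, Et3N, (CH2O)n, MeCN, reflux; 1 M HCl work-up
Reagents that add atoms: paraformaldehyde (formaldehyde), C=O
Why: Casnati–Skattebøl ortho-formylation, in which the magnesium phenoxide delivers formaldehyde to the only free ortho position and a second formaldehyde oxidises the benzylic alkoxide by Oppenauer-type hydride transfer.

Step 3
Reactants: 5 2-hydroxy-3,4,5-trimethoxybenzaldehyde
Product: 6 3,4,5-trimethoxy-2-(prop-2-en-1-yloxy)benzaldehyde
Conditions: allyl bromide, K2CO3, DMF, 50 °C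
Reagents that add atoms: allyl bromide, C=CCBr
Why: Williamson etherification of the phenoxide; the allyl ether is inert to the aldol and hydride steps and is later removed under neutral conditions without touching benzyl ethers.

Step 4
Reactants: 3 2,3,4-trimethoxyphenol
Product: 8 2,3-dimethoxycyclohexa-2,5-diene-1,4-dione, via quinol hemiketal 7 (not isolated)
Conditions: PhI(OAc)2, MeCN/H2O (2:1), 0 °C
Reagents that add atoms: water, O
Why: hypervalent-iodine oxidative dearomatisation of a para-methoxyphenol, in which water adds at the para carbon and the hemiketal collapses to the p-quinone with loss of methanol.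

Step 5
Reactants: 8 2,3-dimethoxycyclohexa-2,5-diene-1,4-dione
Product: 10 1,4-bis(benzyloxy)-2,3-dimethoxybenzene, via hydroquinone 9 (not isolated)
Conditions: Na2S2O4, EtOAc/H2O, rt; then BnBr, K2CO3, DMF, 60 °C (Ar)
Reagents that add atoms: benzyl bromide, BrCc1ccccc1
Why: dithionite reduction of the quinone followed at once by double Williamson O-benzylation, which fixes the oxygens that become the 2'- and 5'-hydroxyls as benzyl ethers.

Step 6
Reactants: 10 1,4-bis(benzyloxy)-2,3-dimethoxybenzene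
Product: 11 1,4-bis(benzyloxy)-5-bromo-2,3-dimethoxybenzene
Conditions: NBS (1.0 equiv), MeCN, 0 °C → rt (dark)
Reagents that add atoms: N-bromosuccinimide, O=C1CCC(=O)N1Br
Why: electrophilic aromatic bromination of a tetra-alkoxybenzene whose two free positions are equivalent by symmetry, so a single monobromide forms.

Step 7
Reactants: 11 1,4-bis(benzyloxy)-5-bromo-2,3-dimethoxybenzene; 12 tert-butyl bromoacetate
Product: 14 tert-butyl [2,5-bis(benzyloxy)-3,4-dimethoxyphenyl]acetate, via Reformatsky reagent 13 (not isolated)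
Conditions: 12, Zn (Me3SiCl-activated), THF, rt; then 11, Pd(dba)2 (2 mol%), P(t-Bu)3 (2 mol%), THF, rt → 50 °C
Reagents that add atoms: none
Why: palladium-catalysed α-arylation of a zinc ester enolate (Negishi-type coupling of a Reformatsky reagent), which tolerates electron-rich ortho-alkoxy aryl bromides and stops at monoarylation.

Step 8
Reactants: 14 tert-butyl [2,5-bis(benzyloxy)-3,4-dimethoxyphenyl]acetate
Product: 15 [2,5-bis(benzyloxy)-3,4-dimethoxyphenyl]acetic acid
Conditions: CF3CO2H/CH2Cl2 (1:4), 0 °C → rt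
Reagents that add atoms: none
Why: acidolysis of the tert-butyl ester with loss of isobutene, under which aryl benzyl and methyl ethers are stable.

Step 9
Reactants: 15 [2,5-bis(benzyloxy)-3,4-dimethoxyphenyl]acetic acid; 16 (4R)-4-benzyl-1,3-oxazolidin-2-one
Product: 18 (4R)-4-benzyl-3-{[2,5-bis(benzyloxy)-3,4-dimethoxyphenyl]acetyl}-1,3-oxazolidin-2-one, via mixed pivalic anhydride 17 (not isolated)
Conditions: PivCl, Et3N, THF, −20 °C; then 16, LiCl, −20 °C → rt
Reagents that add atoms: none
Why: N-acylation of the oxazolidinone through the mixed pivalic anhydride with LiCl activation, the hindered pivaloyl carbonyl directing attack to the arylacetyl carbonyl.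

Step 10
Reactants: 18 (4R)-4-benzyl-3-{[2,5-bis(benzyloxy)-3,4-dimethoxyphenyl]acetyl}-1,3-oxazolidin-2-one; 6 3,4,5-trimethoxy-2-(prop-2-en-1-yloxy)benzaldehyde
Product: 21 (4R)-4-benzyl-3-{(2R,3R)-2-[2,5-bis(benzyloxy)-3,4-dimethoxyphenyl]-3-hydroxy-3-[3,4,5-trimethoxy-2-(prop-2-en-1-yloxy)phenyl]propanoyl}-1,3-oxazolidin-2-one, via boron enolate 19 (not isolated), via boron aldolate 20 (not isolated)
Conditions: Bu2BOTf, i-Pr2NEt, CH2Cl2, 0 °C; then 6, −78 → 0 °C; pH 7 buffer, MeOH, 30% H2O2, 0 °C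
Reagents that add atoms: none
Why: Evans boron syn-aldol, in which the Z-enolate reacts through a Zimmerman–Traxler chair on the face opposite the (R)-benzyl group of the auxiliary, forming the C3–C4 bond and both stereocentres as the (2R,3R) syn adduct (syn in the chain equals 3,4-trans in the chroman).

Step 11
Reactants: 21 the (2R,3R) aldol adduct
Product: 22 (1R,2S)-2-[2,5-bis(benzyloxy)-3,4-dimethoxyphenyl]-1-[3,4,5-trimethoxy-2-(prop-2-en-1-yloxy)phenyl]propane-1,3-diol
Conditions: LiBH4, MeOH (1 equiv), THF, 0 °C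
Reagents that add atoms: none
Why: reductive cleavage of the N-acyloxazolidinone at the exocyclic carbonyl gives the primary alcohol and returns the auxiliary, with no stereocentre touched (the descriptor at C2 changes from R to S only through CIP ranking).

Step 12
Reactants: 22 the allyl-protected 1,3-diol
Product: 23 6-{(1R,2S)-2-[2,5-bis(benzyloxy)-3,4-dimethoxyphenyl]-1,3-dihydroxypropyl}-2,3,4-trimethoxyphenol
Conditions: Pd(PPh3)4 (5 mol%), morpholine, THF, rt
Reagents that add atoms: none
Why: Tsuji–Trost deallylation, in which zerovalent palladium ionises the aryl allyl ether to a π-allyl complex that morpholine traps, under neutral conditions that spare the acid-sensitive benzylic alcohol and the benzyl ethers.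

Step 13
Reactants: 23 the phenol diol
Product: 24 (3S,4R)-3-[2,5-bis(benzyloxy)-3,4-dimethoxyphenyl]-6,7,8-trimethoxy-3,4-dihydro-2H-chromen-4-ol
Conditions: PPh3, DIAD, THF (0.01 M), 0 °C → rt
Reagents that add atoms: none
Why: intramolecular Mitsunobu etherification, in which the primary alcohol is activated in preference to the hindered secondary one and the phenoxide closes ring C by 6-exo displacement at CH2, so neither stereocentre is involved.

Step 14
Reactants: 24 the bis-benzyl isoflavan-4-ol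
Product: 25 (3S,4R)-3-(2,5-dihydroxy-3,4-dimethoxyphenyl)-6,7,8-trimethoxy-3,4-dihydro-2H-chromen-4-ol
Conditions: H2 (1 atm), 10% Pd/C, EtOAc (degassed), rt; filtered under Ar
Reagents that add atoms: none
Why: catalytic hydrogenolysis of the two aryl benzyl ethers, which under neutral, acid-free conditions is much faster than C4–O hydrogenolysis and gives the hydroquinone under a reducing atmosphere.

## Compound list

1 | 2,3,4-trimethoxybenzaldehyde | COc1ccc(C=O)c(OC)c1OC | starting material
2 | 2,3,4-trimethoxyphenyl formate | COc1ccc(OC=O)c(OC)c1OC | intermediate (not isolated)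
3 | 2,3,4-trimethoxyphenol | COc1ccc(O)c(OC)c1OC | intermediate
4 | 6-(hydroxymethyl)-2,3,4-trimethoxyphenol (as magnesium salt) | COc1cc(CO)c(O)c(OC)c1OC | intermediate (not isolated)
5 | 2-hydroxy-3,4,5-trimethoxybenzaldehyde | COc1cc(C=O)c(O)c(OC)c1OC | intermediate
6 | 3,4,5-trimethoxy-2-(prop-2-en-1-yloxy)benzaldehyde | COc1cc(C=O)c(OCC=C)c(OC)c1OC | intermediate
7 | 4-hydroxy-2,3,4-trimethoxycyclohexa-2,5-dien-1-one (racemic) | COC1=C(OC)C(O)(OC)C=CC1=O | intermediate (not isolated)
8 | 2,3-dimethoxycyclohexa-2,5-diene-1,4-dione | COC1=C(OC)C(=O)C=CC1=O | intermediate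
9 | 2,3-dimethoxybenzene-1,4-diol | COc1c(O)ccc(O)c1OC | intermediate (not isolated)
10 | 1,4-bis(benzyloxy)-2,3-dimethoxybenzene | COc1c(OCc2ccccc2)ccc(OCc2ccccc2)c1OC | intermediate
11 | 1,4-bis(benzyloxy)-5-bromo-2,3-dimethoxybenzene | COc1c(OCc2ccccc2)cc(Br)c(OCc2ccccc2)c1OC | intermediate
12 | tert-butyl bromoacetate | CC(C)(C)OC(=O)CBr | starting material
13 | bromo(2-tert-butoxy-2-oxoethyl)zinc | CC(C)(C)OC(=O)C[Zn]Br | intermediate (not isolated)
14 | tert-butyl [2,5-bis(benzyloxy)-3,4-dimethoxyphenyl]acetate | COc1c(OCc2ccccc2)cc(CC(=O)OC(C)(C)C)c(OCc2ccccc2)c1OC | intermediate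
15 | [2,5-bis(benzyloxy)-3,4-dimethoxyphenyl]acetic acid | COc1c(OCc2ccccc2)cc(CC(=O)O)c(OCc2ccccc2)c1OC | intermediate
16 | (4R)-4-benzyl-1,3-oxazolidin-2-one | O=C1N[C@H](Cc2ccccc2)CO1 | starting material
17 | [2,5-bis(benzyloxy)-3,4-dimethoxyphenyl]acetic 2,2-dimethylpropanoic anhydride | COc1c(OCc2ccccc2)cc(CC(=O)OC(=O)C(C)(C)C)c(OCc2ccccc2)c1OC | intermediate (not isolated)
18 | (4R)-4-benzyl-3-{[2,5-bis(benzyloxy)-3,4-dimethoxyphenyl]acetyl}-1,3-oxazolidin-2-one | COc1c(OCc2ccccc2)cc(CC(=O)N2[C@H](Cc3ccccc3)COC2=O)c(OCc2ccccc2)c1OC | intermediate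
19 | (Z)-dibutylboron enolate of 18 | CCCCB(CCCC)O/C(=C\c1cc(OCc2ccccc2)c(OC)c(OC)c1OCc1ccccc1)N1[C@H](Cc2ccccc2)COC1=O | intermediate (not isolated)
20 | O-dibutylboryl aldolate of 21 | O=C(N1[C@H](Cc2ccccc2)COC1=O)[C@H](c1cc(OCc2ccccc2)c(OC)c(OC)c1OCc1ccccc1)[C@@H](OB(CCCC)CCCC)c1cc(OC)c(OC)c(OC)c1OCC=C | intermediate (not isolated)
21 | (4R)-4-benzyl-3-{(2R,3R)-2-[2,5-bis(benzyloxy)-3,4-dimethoxyphenyl]-3-hydroxy-3-[3,4,5-trimethoxy-2-(prop-2-en-1-yloxy)phenyl]propanoyl}-1,3-oxazolidin-2-one | O=C(N1[C@H](Cc2ccccc2)COC1=O)[C@H](c1cc(OCc2ccccc2)c(OC)c(OC)c1OCc1ccccc1)[C@@H](O)c1cc(OC)c(OC)c(OC)c1OCC=C | intermediate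
22 | (1R,2S)-2-[2,5-bis(benzyloxy)-3,4-dimethoxyphenyl]-1-[3,4,5-trimethoxy-2-(prop-2-en-1-yloxy)phenyl]propane-1,3-diol | OC[C@H](c1cc(OCc2ccccc2)c(OC)c(OC)c1OCc1ccccc1)[C@@H](O)c1cc(OC)c(OC)c(OC)c1OCC=C | intermediate
23 | 6-{(1R,2S)-2-[2,5-bis(benzyloxy)-3,4-dimethoxyphenyl]-1,3-dihydroxypropyl}-2,3,4-trimethoxyphenol | OC[C@H](c1cc(OCc2ccccc2)c(OC)c(OC)c1OCc1ccccc1)[C@@H](O)c1cc(OC)c(OC)c(OC)c1O | intermediate
24 | (3S,4R)-3-[2,5-bis(benzyloxy)-3,4-dimethoxyphenyl]-6,7,8-trimethoxy-3,4-dihydro-2H-chromen-4-ol | COc1cc2c(c(OC)c1OC)OC[C@H](c1cc(OCc3ccccc3)c(OC)c(OC)c1OCc1ccccc1)[C@H]2O | intermediate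
25 | (3S,4R)-3-(2,5-dihydroxy-3,4-dimethoxyphenyl)-6,7,8-trimethoxy-3,4-dihydro-2H-chromen-4-ol | COc1cc2c(c(OC)c1OC)OC[C@H](c1cc(O)c(OC)c(OC)c1O)[C@H]2O | target

## Step count and risks

Total step count: 14. Longest linear sequence: 12 steps (steps 1, 4, 5, 6, 7, 8, 9, 10, 11, 12, 13, 14, from 1 to 25). The ring-A branch (steps 2 and 3) joins at step 10.

Steps most likely to fail:

Step 10 (aldol). The risks are slow addition to the hindered, electron-rich aldehyde 6, eroded diastereoselectivity with an α-aryl enolate, and retro-aldol of the doubly activated benzylic aldolate on work-up. The fallback sets out from acid 15 and changes both the auxiliary and the enolate metal. DCC/DMAP coupling with (R)-4-benzyl-1,3-thiazolidine-2-thione gives the N-acyl thiazolidinethione F1. Its chlorotitanium enolate (TiCl4, i-Pr2NEt, N-methylpyrrolidinone, CH2Cl2, −78 → 0 °C) adds to 6, now activated by the Lewis acid, to give the Evans-syn thioimide aldol adduct F2 with the same (2R,3R) configuration. NaBH4 in THF/EtOH then cleaves the thiazolidinethione directly, so the route is rejoined at diol 22, bypassing 21.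

Step 13 (Mitsunobu ring closure). The risks are activation of the electron-rich secondary benzylic alcohol (quinone-methide or elimination products) and the sensitivity of the free ortho-hydroxybenzyl alcohol 23. The fallback sets out from diol 22 while the allyl ether is still in place and replaces the redox dehydration by a sulfonate displacement. Selective sulfonylation of the primary hydroxyl (TsCl, Et3N, Me3N·HCl cat., CH2Cl2, 0 °C) gives the primary mono-tosylate F3. Pd(PPh3)4 with K2CO3 in MeOH at rt then removes the allyl group to the phenol tosylate F4 (not isolated), whose phenoxide closes ring C by intramolecular Williamson etherification. The route is rejoined at 24, bypassing 23.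

Step 14 (final debenzylation). The risk is competing hydrogenolysis of the activated C4–OH to the isoflavan, along with air oxidation of the hydroquinone. The fallback sets out from 24 and masks the benzylic alcohol before the hydrogenolysis. TBSOTf and 2,6-lutidine (CH2Cl2, −78 °C) give the C4 silyl ether F5. H2 with 10% Pd/C in EtOAc removes both benzyl groups to the silyl-protected hydroquinone F6. Bu4NF buffered with AcOH (degassed THF, 0 °C) then frees the C4 hydroxyl, and the route is rejoined at 25.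

## Further compounds

F1 | step 10 | 1-[(4R)-4-benzyl-2-sulfanylidene-1,3-thiazolidin-3-yl]-2-[2,5-bis(benzyloxy)-3,4-dimethoxyphenyl]ethan-1-one | COc1c(OCc2ccccc2)cc(CC(=O)N2[C@H](Cc3ccccc3)CSC2=S)c(OCc2ccccc2)c1OC
F2 | step 10 | (2R,3R)-1-[(4R)-4-benzyl-2-sulfanylidene-1,3-thiazolidin-3-yl]-2-[2,5-bis(benzyloxy)-3,4-dimethoxyphenyl]-3-hydroxy-3-[3,4,5-trimethoxy-2-(prop-2-en-1-yloxy)phenyl]propan-1-one | O=C(N1[C@H](Cc2ccccc2)CSC1=S)[C@H](c1cc(OCc2ccccc2)c(OC)c(OC)c1OCc1ccccc1)[C@@H](O)c1cc(OC)c(OC)c(OC)c1OCC=C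
F3 | step 13 | (2S,3R)-2-[2,5-bis(benzyloxy)-3,4-dimethoxyphenyl]-3-hydroxy-3-[3,4,5-trimethoxy-2-(prop-2-en-1-yloxy)phenyl]propyl 4-methylbenzenesulfonate | Cc1ccc(cc1)S(=O)(=O)OC[C@H](c1cc(OCc2ccccc2)c(OC)c(OC)c1OCc1ccccc1)[C@@H](O)c1cc(OC)c(OC)c(OC)c1OCC=C
F4 | step 13 | (2S,3R)-2-[2,5-bis(benzyloxy)-3,4-dimethoxyphenyl]-3-hydroxy-3-(2-hydroxy-3,4,5-trimethoxyphenyl)propyl 4-methylbenzenesulfonate | Cc1ccc(cc1)S(=O)(=O)OC[C@H](c1cc(OCc2ccccc2)c(OC)c(OC)c1OCc1ccccc1)[C@@H](O)c1cc(OC)c(OC)c(OC)c1O
F5 | step 14 | {[(3S,4R)-3-[2,5-bis(benzyloxy)-3,4-dimethoxyphenyl]-6,7,8-trimethoxy-3,4-dihydro-2H-chromen-4-yl]oxy}(tert-butyl)dimethylsilane | COc1cc2c(c(OC)c1OC)OC[C@H](c1cc(OCc3ccccc3)c(OC)c(OC)c1OCc1ccccc1)[C@H]2O[Si](C)(C)C(C)(C)C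
F6 | step 14 | 2-[(3S,4R)-4-{[tert-butyl(dimethyl)silyl]oxy}-6,7,8-trimethoxy-3,4-dihydro-2H-chromen-3-yl]-5,6-dimethoxybenzene-1,4-diol | COc1cc2c(c(OC)c1OC)OC[C@H](c1cc(O)c(OC)c(OC)c1O)[C@H]2O[Si](C)(C)C(C)(C)C
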